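## Retrosynthetic overview

- **Feature:** in the flavone half, the pyranone ring (O1, C2, C3, C4, C4a, C8a) holds C4 as an isolated carbonyl carbon between C4a of the phloroglucinol ring and C3, and C2 bears the catechol ring (ring B). Cutting C4a–C4, C4–C3 and O1–C2 leaves an ortho-iodophenol, CO and an ethynyl group on the catechol ring.
- The alkyne partner carries the whole flavanone half as its (2R,4R)-4-silyloxyflavan, so no C4 carbonyl meets amine or base. The ethynyl group comes from an aryl aldehyde by one-carbon homologation.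
- The biaryl bond C6 (flavan)–C6' (catechol ring) is cut to a 6-iodoflavan and a 2-formylarylboronate (Suzuki–Miyaura coupling).
- C2 is set (R) by rhodium-catalysed asymmetric 1,4-addition of an arylboronic acid to 6-iodo-5,7-bis(MOM-oxy)chromone. The free 5-OH places that iodine at C6.
- **Ring order:** the benzopyranone of the flavanone half is bought as a chromone, its ring B is added, the catechol ring is coupled on, and the flavone pyranone closes last. Desilylation, oxidation at C4 and global MOM cleavage finish the route.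

Key step: step 13

Assumption: the C6–C6' biaryl axis has three ortho substituents and is not assigned in the target. It is treated as configurationally labile, intermediates may show rotamers, and no axial control is attempted.

Abbreviations: MOM = methoxymethyl, TBS = tert-butyldimethylsilyl. Flavonoid numbering is used (O1, C2, C3, C4, C4a, C5–C8, C8a; primes for ring B).

## Route

Step 1
Reactants: 1 5,7-dihydroxy-4H-chromen-4-one
Product: 2 5-hydroxy-7-(MOM-oxy)-4H-chromen-4-one
Conditions: MOMCl (1.1 equiv), K2CO3 (1.2 equiv), acetone, 0 °C → rt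
Reagents that add atoms: chloromethyl methyl ether (MOMCl), COCCl
Why: Selective MOM ether formation (Williamson-type O-alkylation): the 7-OH is a vinylogous carboxylic acid that carbonate deprotonates, while the 5-OH is tied up in a hydrogen bond to the C4 carbonyl and stays free when one equivalent of MOMCl is used.

Step 2
Reactants: 2 5-hydroxy-7-(MOM-oxy)-4H-chromen-4-one
Product: 3 5-hydroxy-6-iodo-7-(MOM-oxy)-4H-chromen-4-one
Conditions: NIS (1.05 equiv), DMF, rt, dark
Reagents that add atoms: N-iodosuccinimide (NIS), O=C1CCC(=O)N1I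
Why: Electrophilic aromatic iodination under neutral conditions: in 5-hydroxy-7-alkoxy chromones and flavones the free, chelated 5-OH steers NIS to its ortho carbon C6 rather than to C8, and the absence of acid spares the MOM ether.

Step 3
Reactants: 3 5-hydroxy-6-iodo-7-(MOM-oxy)-4H-chromen-4-one
Product: 4 6-iodo-5,7-bis(MOM-oxy)-4H-chromen-4-one
Conditions: NaH, MOMCl, DMF, 0 °C → rt
Reagents that add atoms: chloromethyl methyl ether (MOMCl), COCCl
Why: MOM ether formation via the sodium phenoxide (Williamson-type O-alkylation): irreversible deprotonation by NaH breaks the chelate of the crowded 5-OH, and the flat chromone has no stereocentre that strong base could harm.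

Step 4
Reactants: 4 6-iodo-5,7-bis(MOM-oxy)-4H-chromen-4-one; 5 [4-(MOM-oxy)phenyl]boronic acid
Product: 6 (2R)-6-iodo-5,7-bis(MOM-oxy)-2-[4-(MOM-oxy)phenyl]chroman-4-one
Conditions: [Rh(OH)(cod)]2 (2.5 mol %), (R)-MeO-F12-BIPHEP (5.5 mol %), 5 (2 equiv), toluene–H2O 10:1, 25 °C
Reagents that add atoms: none
Why: Hayashi–Miyaura asymmetric 1,4-addition, a reaction known for chromones including 5,7-dioxygenated ones: the aryl rhodium species bearing the electron-poor (R)-biaryl diphosphine should add to C2 from the face left open by the ligand quadrants and set 2R (the ligand antipode is available should the sense prove opposite), fast protonation of the rhodium enolate forestalls ring opening, and monovalent rhodium at 25 °C leaves the hindered C–I bond alone.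

Step 5
Reactants: 6 (2R)-6-iodo-5,7-bis(MOM-oxy)-2-[4-(MOM-oxy)phenyl]chroman-4-one
Product: 7 (2R,4R)-6-iodo-5,7-bis(MOM-oxy)-2-[4-(MOM-oxy)phenyl]chroman-4-ol (2,4-cis)
Conditions: NaBH4, THF–MeOH 1:1, −10 → 0 °C
Reagents that add atoms: none
Why: Borohydride reduction of a flavanone: hydride adds from the axial side to the half-chair that keeps the 2-aryl group equatorial and should give the 2,4-cis alcohol (4R), and because C4 becomes a ketone again in step 15 any trans epimer is carried along without harm.

Step 6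
Reactants: 7 (2R,4R)-6-iodo-5,7-bis(MOM-oxy)-2-[4-(MOM-oxy)phenyl]chroman-4-ol
Product: 8 (2R,4R)-4-(TBS-oxy)-6-iodo-5,7-bis(MOM-oxy)-2-[4-(MOM-oxy)phenyl]chromane
Conditions: TBSCl, imidazole, DMAP (cat), DMF, 35 °C
Reagents that add atoms: tert-butyldimethylsilyl chloride (TBSCl), CC(C)(C)[Si](C)(C)Cl
Why: Imidazole-promoted silylation of a secondary alcohol: the purely basic medium avoids ionisation of the very electron-rich benzylic C4–O bond, and once C4 is masked no carbonyl remains through which base could open the pyran ring and scramble C2.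

Step 7
Reactants: 9 2-bromo-4,5-dihydroxybenzaldehyde
Product: 10 2-bromo-4,5-bis(MOM-oxy)benzaldehyde
Conditions: MOMCl (2.5 equiv), K2CO3, DMF, 0 °C → rt
Reagents that add atoms: chloromethyl methyl ether (MOMCl), COCCl
Why: Double MOM ether formation (Williamson-type O-alkylation): both catechol hydroxyls are acidic and unhindered, and aldehyde and aryl bromide are inert to carbonate and MOMCl.

Step 8
Reactants: 10 2-bromo-4,5-bis(MOM-oxy)benzaldehyde
Product: 11 4,5-bis(MOM-oxy)-2-(4,4,5,5-tetramethyl-1,3,2-dioxaborolan-2-yl)benzaldehyde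
Conditions: B2pin2, PdCl2(dppf) (3 mol %), KOAc, 1,4-dioxane, 90 °C
Reagents that add atoms: bis(pinacolato)diboron, CC1(C)OB(OC1(C)C)B1OC(C)(C)C(C)(C)O1
Why: Miyaura borylation: the ortho-formyl group speeds oxidative addition into the otherwise electron-rich C–Br bond, and acetate is too weak a base to start Suzuki homocoupling or to touch the aldehyde.

Step 9
Reactants: 8 (2R,4R)-4-(TBS-oxy)-6-iodo-5,7-bis(MOM-oxy)-2-[4-(MOM-oxy)phenyl]chromane; 11 4,5-bis(MOM-oxy)-2-(pinacolboryl)benzaldehyde
Product: 12 2-[(2R,4R)-4-(TBS-oxy)-5,7-bis(MOM-oxy)-2-(4-MOM-oxyphenyl)chroman-6-yl]-4,5-bis(MOM-oxy)benzaldehyde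
Conditions: Pd(OAc)2 (5 mol %), SPhos (10 mol %), K3PO4, 11 (1.8 equiv), toluene–H2O 10:1, 90 °C
Reagents that add atoms: none
Why: Suzuki–Miyaura coupling: SPhos-ligated palladium is the established catalyst for aryl halides flanked by two ortho alkoxy groups and for biaryls with three ortho substituents, the crowded partner is used as the iodide because 2,6-dialkoxyarylboron compounds protodeboronate readily, and C2 is safe under phosphate base since C4 is a silyl ether.

Step 10
Reactants: 12 biaryl aldehyde
Product: 13 (2R,4R)-4-(TBS-oxy)-6-[2-ethynyl-4,5-bis(MOM-oxy)phenyl]-5,7-bis(MOM-oxy)-2-(4-MOM-oxyphenyl)chromane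
Conditions: dimethyl (1-diazo-2-oxopropyl)phosphonate, K2CO3, MeOH–THF 2:1, 0 °C → rt
Reagents that add atoms: dimethyl (1-diazo-2-oxopropyl)phosphonate, COP(=O)(OC)C(=[N+]=[N-])C(C)=O
Why: Ohira–Bestmann variant of the Seyferth–Gilbert homologation: methanolysis of the reagent releases the diazomethylphosphonate anion, which olefinates the non-enolisable aldehyde to a diazoalkene that loses N2 and undergoes a 1,2-shift to the terminal alkyne, under carbonate conditions that leave the secondary TBS ether and the MOM ethers intact.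

Step 11
Reactants: 14 phloroglucinol
Product: 15 3,5-bis(MOM-oxy)phenol
Conditions: MOMCl (2.0 equiv), i-Pr2NEt, DMF, 0 °C → rt
Reagents that add atoms: chloromethyl methyl ether (MOMCl), COCCl
Why: Statistical MOM ether formation (Williamson-type O-alkylation) on a threefold symmetric triol: two equivalents of MOMCl favour the diether, only one diether is possible, and the mono- and triethers are removed by chromatography.

Step 12
Reactants: 15 3,5-bis(MOM-oxy)phenol
Product: 16 2-iodo-3,5-bis(MOM-oxy)phenol
Conditions: NIS (1.0 equiv), CH2Cl2, −40 → 0 °C, dark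
Reagents that add atoms: N-iodosuccinimide (NIS), O=C1CCC(=O)N1I
Why: Electrophilic aromatic iodination: all free ring positions are activated, but the two equivalent carbons ortho to the free OH should win over C4 by number, by hydrogen-bond delivery of NIS from the phenol in a non-polar solvent and by the crowding of C4 between two MOM ethers, and the minor para iodide is separated by chromatography.

Step 13
Reactants: 13 (2R,4R)-4-(TBS-oxy)-6-[2-ethynyl-4,5-bis(MOM-oxy)phenyl]-5,7-bis(MOM-oxy)-2-(4-MOM-oxyphenyl)chromane; 16 2-iodo-3,5-bis(MOM-oxy)phenol; 17 carbon monoxide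
Product: 20 hepta-MOM flavone-substituted (2R,4R)-4-(TBS-oxy)flavan, via ynone 18 (not isolated), via enaminone 19 (not isolated)
Conditions: PdCl2(PPh3)2 (5 mol %), CO (10 bar), 16 (1.5 equiv), Et2NH, 80 °C, autoclave
Reagents that add atoms: diethylamine, CCNCC (its atoms stay only in intermediate 19)
Why: PdCl2(PPh3)2 is reduced in situ to zerovalent palladium, which inserts into the C–I bond of 16; CO insertion gives the aroyl complex of divalent palladium, and transfer of the amine-deprotonated alkyne 13 followed by reductive elimination forges C4a–C4 and C4–C3 in ynone 18. Diethylamine then adds to the alkyne carbon bearing the catechol ring to give enaminone 19, and the neighbouring phenol replaces the amine at that carbon by addition–elimination, forming O1–C2. The closest known reaction type is the carbonylative Sonogashira annulation of ortho-iodophenols with terminal arylalkynes, an established flavone synthesis. The one new ring, the pyranone, closes in the 6-endo mode (6-endo-dig counted on 18, 6-endo-trig on 19); the 5-exo path to the aurone is shut because the amine has already turned the alkyne into a β-amino enone whose only electrophilic carbon is C2. No stereocentre is created, and C2 and C4 of the flavan survive because the masked C4 offers no carbonyl for retro-oxa-Michael opening under the amine. The step needs carbonylative rather than direct coupling (which would end in a 2-arylbenzofuran) and alkyne rather than amine capture of the aroyl palladium: CO pressure without a copper co-catalyst secures the first, and the two ortho oxygen substituents of 16, which shield the aroyl carbon from the bulky secondary amine, favour the second.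

Step 14
Reactants: 20 hepta-MOM flavone-substituted (2R,4R)-4-(TBS-oxy)flavan
Product: 21 hepta-MOM flavone-substituted (2R,4R)-flavan-4-ol
Conditions: TBAF, THF, 0 °C → rt
Reagents that add atoms: none
Why: Fluoride-induced desilylation driven by the strong Si–F bond: MOM ethers, the flavone and the C2 stereocentre are inert to TBAF because there is still no C4 carbonyl.

Step 15
Reactants: 21 hepta-MOM flavone-substituted (2R,4R)-flavan-4-ol
Product: 22 hepta-MOM ether of the target, (2R)-flavanone
Conditions: Dess–Martin periodinane, NaHCO3, CH2Cl2, 0 °C → rt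
Reagents that add atoms: none
Why: Dess–Martin oxidation: ligand exchange at iodine and intramolecular proton abstraction turn the benzylic alcohol into the ketone under near-neutral buffered conditions, so that neither acid ionisation at C4 nor base-induced retro-oxa-Michael racemisation at C2 can set in.

Step 16
Reactants: 22 hepta-MOM ether of the target
Product: 23 target, (2R)-6-[2-(5,7-dihydroxy-4-oxo-4H-chromen-2-yl)-4,5-dihydroxyphenyl]-5,7-dihydroxy-2-(4-hydroxyphenyl)chroman-4-one
Conditions: HCl (1.25 M in MeOH), THF, 40 °C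
Reagents that add atoms: none
Why: Acid-catalysed acetal exchange (MOM cleavage): methanol traps each methoxymethyl cation as dimethoxymethane and so keeps it away from the nucleophilic phloroglucinol rings, and dilute acid at mild temperature does not open the flavanone ring, so that 2R and the 6-aryl (rather than 8-aryl) connectivity are kept.

## Compound list

1 | 5,7-dihydroxy-4H-chromen-4-one | O=c1ccoc2cc(O)cc(O)c12 | starting material
2 | 5-hydroxy-7-(methoxymethoxy)-4H-chromen-4-one | O=c1ccoc2cc(OCOC)cc(O)c12 | intermediate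
3 | 5-hydroxy-6-iodo-7-(methoxymethoxy)-4H-chromen-4-one | O=c1ccoc2cc(OCOC)c(I)c(O)c12 | intermediate
4 | 6-iodo-5,7-bis(methoxymethoxy)-4H-chromen-4-one | O=c1ccoc2cc(OCOC)c(I)c(OCOC)c12 | intermediate
5 | [4-(methoxymethoxy)phenyl]boronic acid | COCOc1ccc(B(O)O)cc1 | starting material
6 | (2R)-6-iodo-5,7-bis(methoxymethoxy)-2-[4-(methoxymethoxy)phenyl]chroman-4-one | O=C1C[C@H](c2ccc(OCOC)cc2)Oc2cc(OCOC)c(I)c(OCOC)c21 | intermediate
7 | (2R,4R)-6-iodo-5,7-bis(methoxymethoxy)-2-[4-(methoxymethoxy)phenyl]chroman-4-ol | O[C@@H]1C[C@H](c2ccc(OCOC)cc2)Oc2cc(OCOC)c(I)c(OCOC)c21 | intermediate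
8 | (2R,4R)-4-(tert-butyldimethylsilyloxy)-6-iodo-5,7-bis(methoxymethoxy)-2-[4-(methoxymethoxy)phenyl]chromane | CC(C)(C)[Si](C)(C)O[C@@H]1C[C@H](c2ccc(OCOC)cc2)Oc2cc(OCOC)c(I)c(OCOC)c21 | intermediate
9 | 2-bromo-4,5-dihydroxybenzaldehyde | O=Cc1cc(O)c(O)cc1Br | starting material
10 | 2-bromo-4,5-bis(methoxymethoxy)benzaldehyde | O=Cc1cc(OCOC)c(OCOC)cc1Br | intermediate
11 | 4,5-bis(methoxymethoxy)-2-(4,4,5,5-tetramethyl-1,3,2-dioxaborolan-2-yl)benzaldehyde | O=Cc1cc(OCOC)c(OCOC)cc1B1OC(C)(C)C(C)(C)O1 | intermediate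
12 | 2-[(2R,4R)-4-(TBS-oxy)-5,7-bis(MOM-oxy)-2-(4-MOM-oxyphenyl)chroman-6-yl]-4,5-bis(MOM-oxy)benzaldehyde | CC(C)(C)[Si](C)(C)O[C@@H]1C[C@H](c2ccc(OCOC)cc2)Oc2cc(OCOC)c(-c3cc(OCOC)c(OCOC)cc3C=O)c(OCOC)c21 | intermediate
13 | (2R,4R)-4-(TBS-oxy)-6-[2-ethynyl-4,5-bis(MOM-oxy)phenyl]-5,7-bis(MOM-oxy)-2-(4-MOM-oxyphenyl)chromane | CC(C)(C)[Si](C)(C)O[C@@H]1C[C@H](c2ccc(OCOC)cc2)Oc2cc(OCOC)c(-c3cc(OCOC)c(OCOC)cc3C#C)c(OCOC)c21 | intermediate
14 | phloroglucinol (benzene-1,3,5-triol) | Oc1cc(O)cc(O)c1 | starting material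
15 | 3,5-bis(methoxymethoxy)phenol | Oc1cc(OCOC)cc(OCOC)c1 | intermediate
16 | 2-iodo-3,5-bis(methoxymethoxy)phenol | Oc1cc(OCOC)cc(OCOC)c1I | intermediate
17 | carbon monoxide | [C-]#[O+] | starting material
18 | ynone: 1-[2-hydroxy-4,6-bis(MOM-oxy)phenyl]-3-aryl-prop-2-yn-1-one, aryl = the flavanyl-substituted catechol ring of 13 | CC(C)(C)[Si](C)(C)O[C@@H]1C[C@H](c2ccc(OCOC)cc2)Oc2cc(OCOC)c(-c3cc(OCOC)c(OCOC)cc3C#CC(=O)c3c(O)cc(OCOC)cc3OCOC)c(OCOC)c21 | intermediate
19 | enaminone: 3-(diethylamino)-1-[2-hydroxy-4,6-bis(MOM-oxy)phenyl]-3-aryl-prop-2-en-1-one, same aryl, alkene geometry not fixed | CC(C)(C)[Si](C)(C)O[C@@H]1C[C@H](c2ccc(OCOC)cc2)Oc2cc(OCOC)c(-c3cc(OCOC)c(OCOC)cc3C(N(CC)CC)=CC(=O)c3c(O)cc(OCOC)cc3OCOC)c(OCOC)c21 | intermediate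
20 | 2-{2-[(2R,4R)-4-(TBS-oxy)-5,7-bis(MOM-oxy)-2-(4-MOM-oxyphenyl)chroman-6-yl]-4,5-bis(MOM-oxy)phenyl}-5,7-bis(MOM-oxy)-4H-chromen-4-one | CC(C)(C)[Si](C)(C)O[C@@H]1C[C@H](c2ccc(OCOC)cc2)Oc2cc(OCOC)c(-c3cc(OCOC)c(OCOC)cc3-c3cc(=O)c4c(OCOC)cc(OCOC)cc4o3)c(OCOC)c21 | intermediate
21 | 2-{2-[(2R,4R)-4-hydroxy-5,7-bis(MOM-oxy)-2-(4-MOM-oxyphenyl)chroman-6-yl]-4,5-bis(MOM-oxy)phenyl}-5,7-bis(MOM-oxy)-4H-chromen-4-one | O[C@@H]1C[C@H](c2ccc(OCOC)cc2)Oc2cc(OCOC)c(-c3cc(OCOC)c(OCOC)cc3-c3cc(=O)c4c(OCOC)cc(OCOC)cc4o3)c(OCOC)c21 | intermediate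
22 | hepta-MOM ether of the target, (2R)-chroman-4-one | O=C1C[C@H](c2ccc(OCOC)cc2)Oc2cc(OCOC)c(-c3cc(OCOC)c(OCOC)cc3-c3cc(=O)c4c(OCOC)cc(OCOC)cc4o3)c(OCOC)c21 | intermediate
23 | (2R)-6-[2-(5,7-dihydroxy-4-oxo-4H-chromen-2-yl)-4,5-dihydroxyphenyl]-5,7-dihydroxy-2-(4-hydroxyphenyl)chroman-4-one | O=C1C[C@H](c2ccc(O)cc2)Oc2cc(O)c(-c3cc(O)c(O)cc3-c3cc(=O)c4c(O)cc(O)cc4o3)c(O)c21 | target

## Step count and risks

- Total step count: 16
- Longest linear sequence: 12 steps (steps 1–6, 9, 10, 13–16)

### Steps most likely to fail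

**Step 13.**
- What may go wrong: oxidative addition into the crowded, electron-rich C–I bond may be slow. Three processes could then compete with the three-component path:
  - direct alkynylation followed by closure to a benzofuran;
  - capture of the aroyl palladium by diethylamine;
  - reductive loss of iodine.
- Fallback: the C4 carbon is brought in as an aldehyde instead of CO. The fallback sets out from 15 and 13 and comes back to the route at 18 and so at 20.
  - Casnati–Skattebøl ortho-formylation of 15 (MgCl2, Et3N, paraformaldehyde, MeCN, reflux) gives 2-hydroxy-4,6-bis(MOM-oxy)benzaldehyde F1.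
  - Allylation (allyl bromide, K2CO3, DMF) gives 2-(allyloxy)-4,6-bis(MOM-oxy)benzaldehyde F2.
  - Alkyne 13 is deprotonated (n-BuLi, one equivalent, THF, −78 °C) to the lithium acetylide F3.
  - F3 adds to F2 to give, after NH4Cl quench, the propargylic alcohol F4 as both carbinol epimers.
  - MnO2 in CH2Cl2 oxidises it to the O-allyl ynone F5.
  - Tsuji–Trost deallylation with Pd(PPh3)4 in Et2NH–THF frees the phenol to give 18. Under the same amine, 18 closes through 19 to 20.

**Step 9.**
- What may go wrong: protodeboronation of the ortho-formyl, para-alkoxy boronate under aqueous base may outrun transmetalation onto a palladium centre crowded by two ortho MOM ethers. The stalled aryl palladium iodide may then be reduced at C6.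
- Fallback: a Negishi coupling with reversed polarity and no water. It sets out from 8 and 10 and comes back at 12.
  - Iodine–magnesium exchange on 8 (i-PrMgCl·LiCl, THF, −20 → 0 °C, assisted by the two chelating MOM ethers) gives the flavan-6-ylmagnesium chloride F6.
  - ZnCl2 converts it into the flavan-6-ylzinc chloride F7.
  - F7 is coupled with bromoaldehyde 10 (Pd(OAc)2, SPhos, THF, 50 °C). The C–Br bond of 10 is activated by the ortho-formyl group, and its aldehyde tolerates arylzinc halides.

**Step 4.**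
- What may go wrong: facial selectivity may be poor. Enantiomeric purity may also erode through β-aryloxide elimination from the rhodium enolate, that is, ring opening and unselective re-closure.
- Fallback: the stereochemistry is set by a reduction instead of by the C–C bond formation. It sets out from 4 and 5 and comes back at 7.
  - The 1,4-addition is run with [Rh(OH)(cod)]2 alone (no chiral ligand) to give the racemic flavanone F8.
  - F8 is resolved by asymmetric transfer hydrogenation (kinetic resolution) with RhCl(Cp*)[(R,R)-TsDPEN] and HCO2H–Et3N (amine in excess) in EtOAc at rt.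
  - The (R,R)-catalyst delivers hydride to give 4R and should reduce the matched (2R)-ketone much faster, giving 2,4-cis alcohol 7.
  - The unreacted (2S)-flavanone F9 is separated by chromatography. It can be racemised with mild base and recycled.

## Further compounds

F1 | step 13 | 2-hydroxy-4,6-bis(methoxymethoxy)benzaldehyde | O=Cc1c(O)cc(OCOC)cc1OCOC
F2 | step 13 | 2-(allyloxy)-4,6-bis(methoxymethoxy)benzaldehyde | C=CCOc1cc(OCOC)cc(OCOC)c1C=O
F3 | step 13 | lithium acetylide of 13 | CC(C)(C)[Si](C)(C)O[C@@H]1C[C@H](c2ccc(OCOC)cc2)Oc2cc(OCOC)c(-c3cc(OCOC)c(OCOC)cc3C#C[Li])c(OCOC)c21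
F4 | step 13 | propargylic alcohol, 1-[2-(allyloxy)-4,6-bis(MOM-oxy)phenyl]-3-aryl-prop-2-yn-1-ol, carbinol epimers | CC(C)(C)[Si](C)(C)O[C@@H]1C[C@H](c2ccc(OCOC)cc2)Oc2cc(OCOC)c(-c3cc(OCOC)c(OCOC)cc3C#CC(O)c3c(OCC=C)cc(OCOC)cc3OCOC)c(OCOC)c21
F5 | step 13 | O-allyl ynone, 1-[2-(allyloxy)-4,6-bis(MOM-oxy)phenyl]-3-aryl-prop-2-yn-1-one | CC(C)(C)[Si](C)(C)O[C@@H]1C[C@H](c2ccc(OCOC)cc2)Oc2cc(OCOC)c(-c3cc(OCOC)c(OCOC)cc3C#CC(=O)c3c(OCC=C)cc(OCOC)cc3OCOC)c(OCOC)c21
F6 | step 9 | (2R,4R)-4-(TBS-oxy)-5,7-bis(MOM-oxy)-2-(4-MOM-oxyphenyl)chroman-6-ylmagnesium chloride | CC(C)(C)[Si](C)(C)O[C@@H]1C[C@H](c2ccc(OCOC)cc2)Oc2cc(OCOC)c([Mg]Cl)c(OCOC)c21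
F7 | step 9 | (2R,4R)-4-(TBS-oxy)-5,7-bis(MOM-oxy)-2-(4-MOM-oxyphenyl)chroman-6-ylzinc chloride | CC(C)(C)[Si](C)(C)O[C@@H]1C[C@H](c2ccc(OCOC)cc2)Oc2cc(OCOC)c([Zn]Cl)c(OCOC)c21
F8 | step 4 | racemic 6-iodo-5,7-bis(MOM-oxy)-2-[4-(MOM-oxy)phenyl]chroman-4-one | O=C1CC(c2ccc(OCOC)cc2)Oc2cc(OCOC)c(I)c(OCOC)c21
F9 | step 4 | (2S)-6-iodo-5,7-bis(MOM-oxy)-2-[4-(MOM-oxy)phenyl]chroman-4-one | O=C1C[C@@H](c2ccc(OCOC)cc2)Oc2cc(OCOC)c(I)c(OCOC)c21
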